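The runs are calculated from invented constants; the scatter is artificial.

The product I am after is the complex with one exchanged. It forms when incoming ligand replaces a ligand on the starting complex and releases leaving ligand. It can exchange further, to the complex with two exchanged and then three, or the capture agent can take it to trapped intermediate, while the incoming ligand can also decompose by itself.

| flask | starting complex | incoming ligand | capture agent | remark | time |
|---|---|---|---|---|---|
| maple | 40 mM | 26 mM | 40 mM | run made earlier |  |
| alder | 40 mM | 110 mM | 40 mM | run made earlier |  |
| dusk | 40 mM | 40.0 mM | 40.0 mM |  | 3.0 min |
| spring | 40 mM | 160 mM | 40.0 mM |  | 3.0 min |
| dawn | 40 mM | 48.0 mM | 40.0 mM |  | 3.0 min |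

- maple (time / s: complex with one exchanged / %, complex with two exchanged / %): 20.0: 12.8, 0; 40.0: 15.8, 0.1; 50.0: 15.7, 0.6; 80.0: 14.6, 0.2; 90.0: 14.0, 0; 120: 11.6, 0
- alder (time / s: complex with one exchanged / %, complex with two exchanged / %): 20.0: 41.1, 0.7; 40.0: 48.0, 2.2; 50.0: 48.1, 2.5; 80.0: 43.8, 2.8; 90.0: 41.8, 3.0; 120: 36.7, 3.0

(each reading ± 0.3 percentage points)

- candidate steps: starting complex + incoming ligand -> leaving ligand + complex with one exchanged; complex with one exchanged + incoming ligand -> leaving ligand + complex with two exchanged; complex with two exchanged + incoming ligand -> leaving ligand + complex with three exchanged; complex with one exchanged + capture agent -> trapped intermediate; incoming ligand -> decomposed reagent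

- which of these holds the largest part of the starting complex at the end of dusk (starting complex / complex with one exchanged / complex with three exchanged / complex with two exchanged)
- which of these holds the largest part of the starting complex at the end of spring (starting complex / complex with one exchanged / complex with three exchanged / complex with two exchanged)
- which of these holds the largest part of the starting complex at the end of dawn (starting complex / complex with one exchanged / complex with three exchanged / complex with two exchanged)
- complex with one exchanged at the end of dawn, in percent of the starting complex charged

I build dawn one process at a time. With the main step by itself, the ligand charge covers the complex charge, so the starting complex is the limiting reagent and the ceiling of the product is 100 percent of its charge; that is a ceiling, not a figure for the end of dawn.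

Now I add decomposition. Maple and alder both stand highest at readings between 40.0 s and 50.0 s, though alder carries 4.23 times as much ligand, so I read the supply as dying on a clock of its own. At 120 s, maple holds 0.00446 /mM of the charged complex per mM of ligand and alder 0.00334 /mM, less per mM. Interpolating these linearly to dawn's ligand gives 20.0% at that time.

Then I add capture. Past the peak the product falls roughly exponentially, and I call this pseudo-first-order constant the capture rate, the net fraction of the product lost per second at a capture agent charge of 40 mM, with whatever is still being made counted in: 0.00575 /s, read from maple's last readings. Alder's reading is 0.00442 /s, but dawn's ligand lies nearer maple's, so I keep maple's.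

The further exchange I set aside, because alder shows 3.0% of the complex with two exchanged against 36.7% of the product. Over the remaining 60.0 s of dawn, the capture rate brings my estimate to 14.2%.

The forecast starts from “the incoming ligand dying quickly”. It names starting complex for dusk, complex with one exchanged for spring and starting complex for dawn, and puts the product in dawn at 14.3%.

The flask puts starting complex ahead in dusk at 65.0%, complex with one exchanged ahead in spring at 32.7%, and starting complex ahead in dawn at 59.2%.

    starting complex + incoming ligand → leaving ligand + complex with one exchanged (k = 0.405 /M/s)
    complex with one exchanged + incoming ligand → leaving ligand + complex with two exchanged (k = 0.0318 /M/s)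
    complex with two exchanged + incoming ligand → leaving ligand + complex with three exchanged (k = 0.0523 /M/s)
    complex with one exchanged + capture agent → trapped intermediate (k = 0.197 /M/s)
    incoming ligand → decomposed reagent (k = 0.0242 /s)

Dawn ends with the product at 14.4%, and at that moment it is made at 0.0252 of the rate at which it is used up. Dusk is charged with the same 40.0 mM of capture agent as dawn, and I apply the capture rate there unchanged. Starting from the 20.5% of product that dusk holds at 1.50 min, it gives 12.2% at the end of dusk, and the flask holds 12.2%.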